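**Plan**

1. Retrosynthesis: the two phenol methyl ethers and the C6 formyl group are removed first; the pyran ring is then opened at O1–C8a together with the C8–CHO bond (aryne disconnection); the tertiary carbinol is cut at C3–C2 (spiro carbon) into a chiral primary iodide and camphenilone; the C4 stereocentre goes back to an auxiliary-bound arylacetic acid.
2. Enabling feature: in the chroman ring (O1, spiro C2, C3, C4, C4a, C8a) the ether oxygen O1 sits on C8a and a formyl carbon on the adjacent C8, with the C7 oxygen next to C8. A single C8–C8a aryne can therefore accept the tethered oxygen at C8a and an electrophile at C8.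
3. Forward order: the side chain is built on the chloroarene (steps 1–8) and joined to the norbornanone (steps 9–10); the pyran ring closes with C8 formylation (step 11); C6 formylation and O-demethylation finish the route. The arene and the norbornane are bought; only the pyran ring is made.
4. Stereochemistry: C4 comes from an Evans alkylation with (R)-4-benzyl-2-oxazolidinone; the bridgeheads come from (−)-camphene; the spiro carbon comes from exo addition to camphenilone, which places oxygen endo.

Key step: step 11

Assumption: the arene must carry chlorine ortho and methoxy groups ortho and para to the side chain (the target's 5,7,8a-oxygen pattern), so it is built from 1-chloro-3,5-dimethoxybenzene; commercial (−)-camphene is used at its supplied optical purity, and its minor enantiomer should end as a diastereomer of 20 removable by chromatography.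

**Route**

Step 1
Reactants: 1 1-chloro-3,5-dimethoxybenzene
Product: 2 2-bromo-1-chloro-3,5-dimethoxybenzene
Conditions: NBS (1.0 equiv), MeCN, 0 °C to rt
Reagents that add atoms: N-bromosuccinimide, O=C1CCC(=O)N1Br
Why: Electrophilic aromatic bromination should enter para to one methoxy group and ortho to the other, that is between Cl and OMe (two equivalent sites), in preference to the position flanked by both methoxy groups, and any isomer is removed by crystallisation.

Step 2
Reactants: 2 2-bromo-1-chloro-3,5-dimethoxybenzene; 3 (2-tert-butoxy-2-oxoethyl)zinc bromide (BrZnCH2CO2t-Bu, commercial ether solution)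
Product: 4 tert-butyl (2-chloro-4,6-dimethoxyphenyl)acetate
Conditions: Pd(dba)2 (2 mol %), P(t-Bu)3 (2 mol %), THF, rt to 50 °C
Reagents that add atoms: none
Why: Palladium-catalysed α-arylation of a Reformatsky zinc enolate (Negishi-type coupling) should occur only at the C–Br bond, since the C–Cl bond is far slower in oxidative addition and the bulky trialkylphosphine accepts ortho-substituted aryl bromides.

Step 3
Reactants: 4 tert-butyl (2-chloro-4,6-dimethoxyphenyl)acetate
Product: 5 (2-chloro-4,6-dimethoxyphenyl)acetic acid
Conditions: CF3CO2H, CH2Cl2, rt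
Reagents that add atoms: none
Why: Acidolysis of the tert-butyl ester with loss of isobutene should free the acid without touching the aryl ethers or the chloride, the open ring positions being too crowded for tert-butylation.

Step 4
Reactants: 5 (2-chloro-4,6-dimethoxyphenyl)acetic acid; 6 (R)-4-benzyl-2-oxazolidinone
Product: 8 (4R)-4-benzyl-3-[(2-chloro-4,6-dimethoxyphenyl)acetyl]-1,3-oxazolidin-2-one, via mixed pivalic anhydride 7 (not isolated)
Conditions: PivCl, Et3N, THF, −20 °C; then 6, LiCl, rt
Reagents that add atoms: none
Why: Mixed-anhydride N-acylation of the oxazolidinone should take place at the less hindered arylacetyl carbonyl of 7, with LiCl and Et3N activating the N–H.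

Step 5
Reactants: 8 (4R)-4-benzyl-3-[(2-chloro-4,6-dimethoxyphenyl)acetyl]-1,3-oxazolidin-2-one; 9 3-bromo-2-methylpropene
Product: 11 (4R)-4-benzyl-3-[(2R)-2-(2-chloro-4,6-dimethoxyphenyl)-4-methylpent-4-enoyl]-1,3-oxazolidin-2-one, via sodium Z-enolate 10 (not isolated)
Conditions: NaN(SiMe3)2, THF, −78 °C; then 9, −78 to −40 °C
Reagents that add atoms: none
Why: In this Evans alkylation the sodium-chelated Z-enolate should be attacked by the allylic bromide on the face away from the benzyl group of the (R)-auxiliary, which sets the new centre as 2R (aryl ranks above the methallyl carbon), and the minor diastereomer is separable.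

Step 6
Reactants: 11 (4R)-4-benzyl-3-[(2R)-2-(2-chloro-4,6-dimethoxyphenyl)-4-methylpent-4-enoyl]-1,3-oxazolidin-2-one
Product: 12 (4R)-4-benzyl-3-[(2R)-2-(2-chloro-4,6-dimethoxyphenyl)-4-methylpentanoyl]-1,3-oxazolidin-2-one
Conditions: H2 (1 atm), RhCl(PPh3)3 (5 mol %), toluene–EtOH, rt
Reagents that add atoms: none
Why: Homogeneous hydrogenation with Wilkinson's catalyst should reduce the unhindered 1,1-disubstituted alkene and leave the aryl chloride, the benzyl group and the α-stereocentre alone.

Step 7
Reactants: 12 (4R)-4-benzyl-3-[(2R)-2-(2-chloro-4,6-dimethoxyphenyl)-4-methylpentanoyl]-1,3-oxazolidin-2-one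
Product: 13 (2R)-2-(2-chloro-4,6-dimethoxyphenyl)-4-methylpentan-1-ol
Conditions: LiBH4, MeOH (1 equiv), THF, 0 °C
Reagents that add atoms: none
Why: Hydride attack at the exocyclic imide carbonyl (reductive auxiliary cleavage) should release the primary alcohol and the intact auxiliary without enolising the α-aryl centre.

Step 8
Reactants: 13 (2R)-2-(2-chloro-4,6-dimethoxyphenyl)-4-methylpentan-1-ol
Product: 14 1-chloro-2-[(2R)-1-iodo-4-methylpentan-2-yl]-3,5-dimethoxybenzene
Conditions: I2, PPh3, imidazole, CH2Cl2, 0 °C to rt
Reagents that add atoms: iodine, II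
Why: Appel-type iodination through the alkoxyphosphonium salt is an SN2 displacement at the primary carbon and does not involve the neighbouring stereocentre.

Step 9
Reactants: 15 (−)-camphene [(1S,4R)-2,2-dimethyl-3-methylidenebicyclo[2.2.1]heptane]
Product: 17 (1R,4S)-3,3-dimethylbicyclo[2.2.1]heptan-2-one (camphenilone), via spiro ozonide 16 (not isolated)
Conditions: O3, CH2Cl2, −78 °C; then Me2S, −78 °C to rt
Reagents that add atoms: ozone, [O-][O+]=O
Why: Ozonolysis of the exocyclic methylene with reductive work-up should give the ketone, whose bridgehead centres are untouched and which cannot enolise (quaternary carbon on one side, bridgehead on the other).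

Step 10
Reactants: 14 1-chloro-2-[(2R)-1-iodo-4-methylpentan-2-yl]-3,5-dimethoxybenzene; 17 (1R,4S)-camphenilone
Product: 20 (1R,2R,4S)-2-[(2S)-2-(2-chloro-4,6-dimethoxyphenyl)-4-methylpentyl]-3,3-dimethylbicyclo[2.2.1]heptan-2-ol (hydroxyl endo), via primary alkyllithium 18 (not isolated), via alkylcerium dichloride 19 (not isolated)
Conditions: 14, t-BuLi (2.0 equiv), Et2O–pentane, −78 °C; CeCl3 (dried), THF, −78 °C; then 17 (1.5 equiv), −78 to 0 °C; aq. NH4Cl
Reagents that add atoms: none
Why: Iodine–lithium exchange and transmetalation give an organocerium reagent (Imamoto addition) that is nucleophilic but weakly basic and should add to the hindered, non-enolisable carbonyl from the exo face, the side of the one-carbon bridge, so that the chain ends exo and the hydroxyl endo (2R).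

Step 11
Reactants: 20 (1R,2R,4S)-2-[(2S)-2-(2-chloro-4,6-dimethoxyphenyl)-4-methylpentyl]-3,3-dimethylbicyclo[2.2.1]heptan-2-ol
Product: 24 (1'R,2R,4S,4'S)-4-isobutyl-5,7-dimethoxy-3',3'-dimethylspiro[chromane-2,2'-bicyclo[2.2.1]heptane]-8-carbaldehyde, via aryne alkoxide 21 (not isolated), via C8 aryllithium 22 (not isolated), via lithium hemiaminal alkoxide 23 (not isolated)
Conditions: LiTMP (lithium 2,2,6,6-tetramethylpiperidide, 4 equiv), THF, −78 to 0 °C; then DMF (6 equiv), −78 °C to rt; aq. NH4Cl
Reagents that add atoms: N,N-dimethylformamide, CN(C)C=O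
Why: The amide base first forms the lithium alkoxide and then takes the one ring proton ortho to chlorine, which also lies next to a methoxy group; loss of LiCl from that anion is irreversible, whereas metalation between the two methoxy groups is reversible and unproductive, so the C8–C8a aryne 21 should form. The tethered tertiary alkoxide adds at C8a in a six-membered closure with the aryne bond exocyclic to the new ring (6-exo-dig), forming O1–C8a and the pyran ring; C8a is the only aryne carbon within reach and also the electronically preferred one, because the charge then develops at C8 beside the inductively stabilising C7 methoxy group. The aryllithium 22, held between two oxygens, is formylated by DMF through hemiaminal alkoxide 23, which collapses to the C8 aldehyde on work-up. The closest known reaction type is the amide-base benzyne cyclisation of haloarene-tethered alkoxides to chromans, combined with electrophilic quench of the resulting aryl anion. No stereocentre is created, and C4, the spiro carbon and the bridgeheads are carried through under non-epimerising basic conditions. Regiochemistry is the only selectivity required and is secured by the position of chlorine, the tether length and the C7 methoxy group.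

Step 12
Reactants: 24 (1'R,2R,4S,4'S)-4-isobutyl-5,7-dimethoxy-3',3'-dimethylspiro[chromane-2,2'-bicyclo[2.2.1]heptane]-8-carbaldehyde
Product: 26 (1'R,2R,4S,4'S)-4-isobutyl-5,7-dimethoxy-3',3'-dimethylspiro[chromane-2,2'-bicyclo[2.2.1]heptane]-6,8-dicarbaldehyde, via C6 chloro(methoxy)methyl adduct 25 (not isolated)
Conditions: Cl2CHOMe (2 equiv), TiCl4 (3 equiv), CH2Cl2, −78 to −20 °C; ice–water
Reagents that add atoms: dichloromethyl methyl ether, COC(Cl)Cl; water, O
Why: Rieche formylation should take the one remaining ring position, C6, which is ortho to both methoxy groups and para to O1 and so still reactive despite the C8 aldehyde, while low temperature and short contact limit Lewis-acid ionisation of the tertiary spiro ether.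

Step 13
Reactants: 26 (1'R,2R,4S,4'S)-4-isobutyl-5,7-dimethoxy-3',3'-dimethylspiro[chromane-2,2'-bicyclo[2.2.1]heptane]-6,8-dicarbaldehyde
Product: 27 (1'R,2R,4S,4'S)-5,7-dihydroxy-4-isobutyl-3',3'-dimethylspiro[chromane-2,2'-bicyclo[2.2.1]heptane]-6,8-dicarbaldehyde (CNP0150011.1)
Conditions: NaSEt (6 equiv), degassed DMF, 110 °C; then 1 M HCl, 0 °C
Reagents that add atoms: none
Why: Thiolate SN2 O-demethylation should cleave both methyl ethers because each lies ortho to a formyl group and leaves as a stabilised, vinylogous carboxylate-type phenoxide, and the basic medium spares the acid-labile tertiary ether and all stereocentres.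

**Compound list**

1 | 1-chloro-3,5-dimethoxybenzene | COc1cc(Cl)cc(OC)c1 | starting material
2 | 2-bromo-1-chloro-3,5-dimethoxybenzene | COc1cc(Cl)c(Br)c(OC)c1 | intermediate
3 | (2-tert-butoxy-2-oxoethyl)zinc bromide | CC(C)(C)OC(=O)C[Zn]Br | starting material
4 | tert-butyl (2-chloro-4,6-dimethoxyphenyl)acetate | CC(C)(C)OC(=O)Cc1c(Cl)cc(OC)cc1OC | intermediate
5 | (2-chloro-4,6-dimethoxyphenyl)acetic acid | OC(=O)Cc1c(Cl)cc(OC)cc1OC | intermediate
6 | (R)-4-benzyl-2-oxazolidinone | O=C1N[C@H](Cc2ccccc2)CO1 | starting material
7 | (2-chloro-4,6-dimethoxyphenyl)acetic pivalic anhydride (not isolated) | CC(C)(C)C(=O)OC(=O)Cc1c(Cl)cc(OC)cc1OC | intermediate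
8 | (4R)-4-benzyl-3-[(2-chloro-4,6-dimethoxyphenyl)acetyl]-1,3-oxazolidin-2-one | O=C(Cc1c(Cl)cc(OC)cc1OC)N1[C@H](Cc2ccccc2)COC1=O | intermediate
9 | 3-bromo-2-methylpropene | C=C(C)CBr | starting material
10 | sodium Z-enolate of 8 (not isolated) | [Na+].[O-]/C(=C\c1c(Cl)cc(OC)cc1OC)N1[C@H](Cc2ccccc2)COC1=O | intermediate
11 | (4R)-4-benzyl-3-[(2R)-2-(2-chloro-4,6-dimethoxyphenyl)-4-methylpent-4-enoyl]-1,3-oxazolidin-2-one | C=C(C)C[C@H](c1c(Cl)cc(OC)cc1OC)C(=O)N1[C@H](Cc2ccccc2)COC1=O | intermediate
12 | (4R)-4-benzyl-3-[(2R)-2-(2-chloro-4,6-dimethoxyphenyl)-4-methylpentanoyl]-1,3-oxazolidin-2-one | CC(C)C[C@H](c1c(Cl)cc(OC)cc1OC)C(=O)N1[C@H](Cc2ccccc2)COC1=O | intermediate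
13 | (2R)-2-(2-chloro-4,6-dimethoxyphenyl)-4-methylpentan-1-ol | CC(C)C[C@H](c1c(Cl)cc(OC)cc1OC)CO | intermediate
14 | 1-chloro-2-[(2R)-1-iodo-4-methylpentan-2-yl]-3,5-dimethoxybenzene | CC(C)C[C@H](c1c(Cl)cc(OC)cc1OC)CI | intermediate
15 | (−)-camphene, (1S,4R)-2,2-dimethyl-3-methylidenebicyclo[2.2.1]heptane | C=C2[C@@H]1CC[C@@H](C1)C2(C)C | starting material
16 | camphene ozonide, spiro 1,2,4-trioxolane on the norbornane carbon (not isolated) | C1OC2(OO1)[C@@H]1CC[C@@H](C1)C2(C)C | intermediate
17 | (1R,4S)-3,3-dimethylbicyclo[2.2.1]heptan-2-one (camphenilone) | O=C2[C@@H]1CC[C@@H](C1)C2(C)C | intermediate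
18 | primary alkyllithium from 14 (not isolated) | CC(C)C[C@H](c1c(Cl)cc(OC)cc1OC)C[Li] | intermediate
19 | alkylcerium dichloride from 18 (not isolated) | CC(C)C[C@H](c1c(Cl)cc(OC)cc1OC)C[Ce](Cl)Cl | intermediate
20 | (1R,2R,4S)-2-[(2S)-2-(2-chloro-4,6-dimethoxyphenyl)-4-methylpentyl]-3,3-dimethylbicyclo[2.2.1]heptan-2-ol, hydroxyl endo | CC(C)C[C@H](c1c(Cl)cc(OC)cc1OC)C[C@@]2(O)[C@@H]1CC[C@@H](C1)C2(C)C | intermediate
21 | lithium alkoxide of the C8–C8a aryne from 20 (not isolated) | CC(C)C[C@H](C1=C(OC)C=C(OC)C#C1)C[C@@]2([O-])[C@@H]1CC[C@@H](C1)C2(C)C.[Li+] | intermediate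
22 | 8-lithio-4-isobutyl-5,7-dimethoxy spirochroman (not isolated) | CC(C)C[C@H]1C[C@@]2(Oc3c([Li])c(OC)cc(OC)c31)[C@@H]1CC[C@@H](C1)C2(C)C | intermediate
23 | lithium alkoxide of the C8 dimethylamino carbinol, DMF adduct of 22 (not isolated) | CC(C)C[C@H]1C[C@@]2(Oc3c(C([O-])N(C)C)c(OC)cc(OC)c31)[C@@H]1CC[C@@H](C1)C2(C)C.[Li+] | intermediate
24 | (1'R,2R,4S,4'S)-4-isobutyl-5,7-dimethoxy-3',3'-dimethylspiro[chromane-2,2'-bicyclo[2.2.1]heptane]-8-carbaldehyde, O1 endo on the norbornane | CC(C)C[C@H]1C[C@@]2(Oc3c(C=O)c(OC)cc(OC)c31)[C@@H]1CC[C@@H](C1)C2(C)C | intermediate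
25 | 6-[chloro(methoxy)methyl] derivative of 24 (not isolated) | CC(C)C[C@H]1C[C@@]2(Oc3c(C=O)c(OC)c(C(Cl)OC)c(OC)c31)[C@@H]1CC[C@@H](C1)C2(C)C | intermediate
26 | (1'R,2R,4S,4'S)-4-isobutyl-5,7-dimethoxy-3',3'-dimethylspiro[chromane-2,2'-bicyclo[2.2.1]heptane]-6,8-dicarbaldehyde | CC(C)C[C@H]1C[C@@]2(Oc3c(C=O)c(OC)c(C=O)c(OC)c31)[C@@H]1CC[C@@H](C1)C2(C)C | intermediate
27 | (1'R,2R,4S,4'S)-5,7-dihydroxy-4-isobutyl-3',3'-dimethylspiro[chromane-2,2'-bicyclo[2.2.1]heptane]-6,8-dicarbaldehyde, CNP0150011.1 | CC(C)C[C@H]1C[C@@]2(Oc3c(C=O)c(O)c(C=O)c(O)c31)[C@@H]1CC[C@@H](C1)C2(C)C | target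

**Step count**

Total: 13 steps. Longest linear sequence: 12 steps (steps 1–8 and 10–13, from 1-chloro-3,5-dimethoxybenzene); the camphenilone branch is the single step 9.

**Steps most likely to fail**

Step 11. The hindered tertiary lithium alkoxide may close too slowly, so that the aryne is intercepted by the amide base or its amine. The C8 anion may also be protonated by tetramethylpiperidine before DMF arrives, with proton shuffling toward C6. Partial C6 formylation would not be a loss, since step 12 converges such material on 26. If cyclisation itself fails, the fallback sets out from 20 and closes the ring by palladium-catalysed intramolecular C–O coupling of the tertiary alcohol with the aryl chloride (Pd(OAc)2, 2-(di-tert-butylphosphino)-1,1'-binaphthyl, Cs2CO3, toluene, 90 °C). This should give the unformylated 4-isobutyl-5,7-dimethoxy spirochroman F1. Twofold Rieche formylation of F1 (excess Cl2CHOMe, TiCl4, CH2Cl2, −78 to 0 °C) at C8 and C6 returns to the route at 26.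

Step 10. During iodine–lithium exchange the primary alkyllithium may metalate the chloroarene ring of a second molecule and trigger premature loss of LiCl. On the ketone, β-hydride transfer or sluggish addition may compete, and exo selectivity may erode with the bulky chain. The fallback sets out from 14 and 17 and inverts the order of events in a Barbier coupling: SmI2 (samarium diiodide, 2.5 equiv) with NiI2 (1 mol %) in THF at rt reduces the iodide in the presence of the ketone. The aryl chloride is inert under these conditions, and no basic organometallic accumulates. The coupling returns directly to 20 and makes no compound outside the list (entry F0).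

Step 12. TiCl4 may ionise the tertiary C2–O1 bond, giving a camphene-hydro-type cation that opens the ring and undergoes Wagner–Meerwein shift, faster than the deactivated ring is formylated. The fallback sets out from 24 and works under basic conditions only. Lithium 4-methylpiperazin-1-ide in THF at −20 °C masks the aldehyde as the lithium α-(4-methylpiperazin-1-yl) alkoxide F2. n-BuLi then metalates C6 between the two methoxy groups (directed ortho-metalation) to give the 6-lithio species F3. DMF gives the dilithium bis(hemiaminal alkoxide) F4, and aqueous work-up releases both aldehydes, returning to the route at 26.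

**Further compounds**

F1 | step 11 | (1'R,2R,4S,4'S)-4-isobutyl-5,7-dimethoxy-3',3'-dimethylspiro[chromane-2,2'-bicyclo[2.2.1]heptane] | CC(C)C[C@H]1C[C@@]2(Oc3cc(OC)cc(OC)c31)[C@@H]1CC[C@@H](C1)C2(C)C
F0 | step 10 | none | none
F2 | step 12 | lithium α-(4-methylpiperazin-1-yl) alkoxide of 24 | CC(C)C[C@H]1C[C@@]2(Oc3c(C([O-])N4CCN(C)CC4)c(OC)cc(OC)c31)[C@@H]1CC[C@@H](C1)C2(C)C.[Li+]
F3 | step 12 | 6-lithio derivative of F2 | CC(C)C[C@H]1C[C@@]2(Oc3c(C([O-])N4CCN(C)CC4)c(OC)c([Li])c(OC)c31)[C@@H]1CC[C@@H](C1)C2(C)C.[Li+]
F4 | step 12 | dilithium bis(hemiaminal alkoxide), DMF adduct of F3 | CC(C)C[C@H]1C[C@@]2(Oc3c(C([O-])N4CCN(C)CC4)c(OC)c(C([O-])N(C)C)c(OC)c31)[C@@H]1CC[C@@H](C1)C2(C)C.[Li+].[Li+]
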